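## Structural features

Compound 43 is a germacranolide: a ten-membered carbocycle (C1–C10) fused at C6–C7 to an α-methylene-γ-butyrolactone (O6–C12, C11=C13), with H6 and H7 cis. The ring carries a cis 1,10-epoxide (C10 methylated), a ring-cis trisubstituted C4=C5 alkene whose C4 bears the free C15 hydroxymethyl group, an acetate at C3 and a methacrylate at C8. There are six stereocentres (1R,3S,6S,7R,8R,10S). C6, C7 and C8 are contiguous, with O6, C11 and O8 on one face; C3 faces C6 across the C4=C5 bond; the epoxide oxygen lies on the same face as O8. Fragile elements are the two Michael acceptors, the trisubstituted epoxide in a medium ring that also holds an alkene (transannular opening under acid), the allylic acetate next to a free primary allylic alcohol (acyl shift under base), and the lactone, which can move from O6 to O8 once O8 is free. The real difficulty is a ten-membered ring with two cis alkenes and stereocentres that must be set on a conformationally mobile ring. The key step exploits the fact that C3 and C8 are both oxygenated and 1,6-related. Joining them gives a six-membered ring (C3, C2, C1, C10, C9, C8) whose alkene is the later Z C1=C10. Its two alkenyl arms (C4=C5 on C3, C7=C6 on C8) flank the C3–C8 bond as a 1,5-diene, the array of an oxy-Cope ring expansion.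

## Logic of the disconnections

43 to 40. The O15–Si bond, the O8–acyl bond and the two C–O bonds of the epoxide are cut, in that order backwards (42, 41, 40). The acid- and base-sensitive groups are thereby made last, and the free O8 of 40 can steer the oxidant. 40 has neither epoxide nor methacrylate. The forward steps must deliver oxygen syn to O8 and must acylate and desilylate without a base that could move the acetate or the lactone.

40 to 39. The C8–H bond is cut, giving a C8 ketone. While C8 is a ketone, O8 cannot compete with O6 for C12. The forward reduction must choose one face and leave C11=C13 alone.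

39 to 33. The O6–C12 lactone bond, the C11=C13 bond and the oxidation level of C12 are taken back through 37, 36, 35 and 34. C13 is put on at the aldehyde stage under amine catalysis, so no lactone enolate is needed and the C3 acetate can already be present. The demand is that O6 is unmasked only after C3 has ceased to be a ketone (a cis γ-hydroxy enone would close to a cyclic hemiketal and a furan), and that the trityl ether is removed beside a silyl ether.

33 to 31. The acetyl–O3 bond and the C3–H bond are cut, giving an enone. The forward hydride must be reagent-controlled and must take the enone before the saturated C8 ketone.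

31 to 28. The O15–Si bond, the C4–C15 bond and the C4–iodine bond are cut (30, 29, 28). C15 enters as a one-carbon unit by cross-coupling on an α-iodoenone. Iodine cannot be used while the C7=C8 enol ether is present, so its hydrolysis must come first.

28 to 26. The C8 carbonyl is traced to the methyl enol ether and the C4=C5 bond to the silyl enol ether (27, 26). The forward protonation at C7 must place H7 cis to H6.

26 to 24 (key). The C5–C6 bond is cut and C3 is rejoined to C8. The ten-membered ring shrinks to a cyclohexene, and C6 becomes an sp2 enol-ether carbon. The demands are a trans arrangement of the two alkenyl groups, an E enol ether and a free C3 alkoxide. The configurations of 24 and 26 were checked against the chair transition state and against 43 and need no correction.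

24 to 22 and 23. The C3–C4 bond is cut. Vinyl adds to an α-methoxy ketone, and chelation must put it anti to the alkenyl arm.

22 to 19. Only functional groups change (21, 20, 19): the C3 carbonyl comes from a silyl-protected carbinol and the O8 methyl from the tertiary alkoxide. The C3 stereocentre exists only to set C8 and is then erased.

19 to 7 and 16. The C7–C8 bond is cut. The nucleophile is a β-alkoxyalkenyl metal with the metal anti to oxygen. The forward step needs a metal that does not expel the alkoxide and that adds trans to the silyloxy group. For that reason an organocerium reagent is used, not the bare alkenyllithium.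

16 to 8, 9 and 11. The C7–iodine and C6–H bonds are cut (syn hydrometalation of the ynol ether 14), then the O12–trityl bond, the C7–C11 bond (acetylide plus 11) and the O–C6 bond (8 plus 9). The syn addition fixes the E geometry that the key step needs.

7 to 1 and 5. The C1=C10 bond is cut (metathesis of 6), then C8–C9 (5 on the amide 4), the silyl ether, the amide and the hydroxyl (3, 2, 1). An acyloin from a cycloaddition of isoprene would be racemic, and its two oxygens could not be told apart. The chiral-pool route fixes both the absolute configuration and the position of the methyl group.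

## Other disconnections considered

Alternative 1: The cut is C1–C2. In the forward step the kinetic potassium enolate of the methyl enone in the open-chain keto aldehyde A1 adds through C2 to the C1 aldehyde, giving the ten-membered β-hydroxy enone A2. Potassium is held between the aldehyde oxygen and the C10 acetal oxygen.
- In its favour: the aldehyde cannot enolise. C6, C7, C8 and C10 are made on an open chain by reagent-controlled methods. C13 is already in place. The C1 hydroxyl and the C10 oxygen allow the epoxide to be closed by displacement, so its configuration would not depend on ring conformation. On these three points (C7/C8 control, C13, epoxide) it is better than the chosen plan.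
- Against it here: an end-to-end closure of a ten-membered ring needs high dilution and fights transannular strain. The aldol is reversible and the product can dehydrate to the C1=C2 dienone. The Z trisubstituted enone must be made selectively in an open chain. Five silyl ethers and an acetal must later be told apart, and the C3 ketone must still be reduced.
- Comparison: in structure, the chosen plan enlarges an existing ring instead of closing a large one. In mechanism, its rearrangement is made irreversible by the alkoxide-to-enolate change. In step economy the two are about equal, because A1 with four stereocentres would need a long linear sequence.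

Alternative 2: The cut is C7–C8. CrCl2 (divalent chromium) turns the bromomethyl butenolide aldehyde A3 into an allylchromium species that adds through C7 to the C8 aldehyde. This gives the ten-membered alcohol A4 and moves the alkene to C11=C13.
- In its favour: ring, C7, C8 and the α-methylene lactone arise in one mild step that tolerates the acetate and the silyl ether. A4 is the same compound as 40, three steps from 43. The chosen plan reaches 40 only thirteen steps after its ring is formed, so after the key step this alternative is clearly better in step economy. The Z C1=C10 geometry is secured beforehand, equal to the chosen plan.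
- Against it here: A3 must already hold two Z trisubstituted alkenes, C3, C6 and a β,γ-unsaturated aldehyde that drifts into conjugation. The ring is closed end to end at high dilution. Two stereocentres are set at once in a macrocyclic transition state, so the cis H6/H7 relation and the C7/C8 relation are hard to predict. Reduction or dimerisation of the allylic bromide can compete.
- Comparison: the chosen key step sets only C6, but stereospecifically through a chair. This one sets two centres with less certainty. Overall length depends on how short a route to A3 can be.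

Alternative 3: The cut is made by first joining C6 to C10, giving the hydroazulenol mesylate A5. Its C6 alkoxide fragments (Grob), breaking C6–C10 and expelling the C1 mesylate, to give the Z,Z-cyclodecadienone A6.
- In its favour: the ring is again made by opening a smaller bicycle, irreversibly and without dilution. The Z C1=C10 alkene follows from the anti-periplanar arrangement. On both points it is equal to the chosen plan. C3, C7 and C8 are set on a rigid bicycle, which is better than setting them on the ten-membered ring.
- Against it here: A5 needs five stereocentres, a quaternary C10 and a correctly oriented mesylate, so the front end is long. After fragmentation C6 is a ketone next to an epimerisable C7 and must be reduced selectively on the mobile ring. The chosen plan fixes this centre by chirality transfer. Lactonisation, α-methylenation through a lactone enolate, exchange of two protecting groups for the esters and epoxidation still follow.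
- Comparison: it is equal in ring-forming logic, better for C3/C7/C8, worse for C6, and probably longer overall.

Key step: step 15

Remark: compounds 1, 5, 8, 9, 11 and 23 are taken as purchased. Enone 27 is written ring-cis because that is the stable geometry of a cyclodec-2-enone, and any ring-trans isomer would be equilibrated by the reversible pyridine addition of step 18. Germacrane numbering is used for all ring compounds. PMB = 4-methoxybenzyl, Tr = triphenylmethyl, TIPS = triisopropylsilyl, TBS = tert-butyldimethylsilyl.

Step 1
Reactants: 1 D-allylglycine, (R)-2-aminopent-4-enoic acid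
Product: 2 (R)-2-hydroxypent-4-enoic acid
Conditions: NaNO2, 1 M H2SO4, H2O, 0 °C to rt
Reagents that add atoms: water, O
Why: Diazotisation of an α-amino acid; the carboxylate displaces N2 to an α-lactone that water reopens, so two inversions give net retention and the (R) centre is kept.

Step 2
Reactants: 2 (R)-2-hydroxypent-4-enoic acid
Product: 3 (R)-2-hydroxy-N-methoxy-N-methylpent-4-enamide
Conditions: MeNHOMe·HCl, EDC·HCl, HOBt, N-methylmorpholine, CH2Cl2, 0 °C to rt
Reagents that add atoms: N,O-dimethylhydroxylamine hydrochloride, CNOC.Cl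
Why: Carbodiimide amide coupling to the Weinreb amide; the amine outcompetes the secondary hydroxyl, and the stereocentre is not touched.

Step 3
Reactants: 3 (R)-2-hydroxy-N-methoxy-N-methylpent-4-enamide
Product: 4 (R)-N-methoxy-N-methyl-2-(triisopropylsilyloxy)pent-4-enamide
Conditions: TIPSOTf, 2,6-lutidine, CH2Cl2, 0 °C
Reagents that add atoms: triisopropylsilyl trifluoromethanesulfonate, CC(C)[Si](C(C)C)(C(C)C)OS(=O)(=O)C(F)(F)F
Why: Silylation with a silyl triflate; the bulky TIPS group is chosen because it should not migrate to a neighbouring alkoxide in step 11 and because it shields one face of ketone 7 in step 10.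

Step 4
Reactants: 4 (R)-N-methoxy-N-methyl-2-(triisopropylsilyloxy)pent-4-enamide; 5 2-methylallylmagnesium chloride
Product: 6 (R)-2-methyl-5-(triisopropylsilyloxy)octa-1,7-dien-4-one
Conditions: THF, −78 to −20 °C; cold aq. NH4Cl
Reagents that add atoms: none
Why: Weinreb ketone synthesis; the chelated tetrahedral intermediate stops at the ketone and protects the α-centre, and the cold buffered quench should keep the β,γ-alkene out of conjugation.

Step 5
Reactants: 6 (R)-2-methyl-5-(triisopropylsilyloxy)octa-1,7-dien-4-one
Product: 7 (R)-5-methyl-2-(triisopropylsilyloxy)cyclohex-4-en-1-one (C8 ketone, C3 silyloxy)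
Conditions: second-generation Grubbs catalyst RuCl2(=CHPh)(PCy3)(H2IMes) (5 mol %), 1,4-benzoquinone (10 mol %), CH2Cl2, 40 °C
Reagents that add atoms: none
Why: Ring-closing metathesis of a 1,7-diene to a cyclohexene with loss of ethene; the ring forces the Z C1=C10 geometry and the methyl group sits unambiguously on the carbon next to C9.

Step 6
Reactants: 8 4-methoxybenzyl alcohol; 9 trichloroethene
Product: 10 1-{[(E)-1,2-dichloroethenyl]oxymethyl}-4-methoxybenzene
Conditions: KH, THF, 0 °C; then 9, rt
Reagents that add atoms: none
Why: Base-induced elimination of trichloroethene to dichloroethyne and addition of the potassium alkoxide, the standard entry to 1,2-dichlorovinyl ethers.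

Step 7
Reactants: 10 1-{[(E)-1,2-dichloroethenyl]oxymethyl}-4-methoxybenzene; 11 oxirane
Product: 13 4-[(4-methoxybenzyl)oxy]but-3-yn-1-ol, via lithium alkoxyethynide 12 (not isolated)
Conditions: n-BuLi (2.2 equiv), THF, −78 to −40 °C; then BF3·OEt2, 11, −78 °C
Reagents that add atoms: none
Why: Two equivalents of butyllithium convert the dichlorovinyl ether into the lithium alkoxyethynide (elimination, then chlorine–lithium exchange); BF3-assisted opening of the epoxide by the acetylide gives the homopropargylic alcohol with C11 and C12 in place.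

Step 8
Reactants: 13 4-[(4-methoxybenzyl)oxy]but-3-yn-1-ol
Product: 14 1-methoxy-4-({[4-(trityloxy)but-1-yn-1-yl]oxy}methyl)benzene
Conditions: Ph3CCl, Et3N, DMAP (cat.), CH2Cl2, rt
Reagents that add atoms: chlorotriphenylmethane, ClC(c1ccccc1)(c1ccccc1)c1ccccc1
Why: Tritylation of the primary alcohol; the trityl ether withstands fluoride, bases and organometallic reagents up to step 22 and leaves under mild acid in step 23.

Step 9
Reactants: 14 1-methoxy-4-({[4-(trityloxy)but-1-yn-1-yl]oxy}methyl)benzene
Product: 16 1-({[(E)-2-iodo-4-(trityloxy)but-1-en-1-yl]oxy}methyl)-4-methoxybenzene, via alkenylzirconocene chloride 15 (not isolated)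
Conditions: Cp2Zr(H)Cl, THF, 0 °C to rt; then I2 (1.0 equiv), −78 °C
Reagents that add atoms: iodine, [I][I]
Why: Hydrozirconation is a syn addition; hydride goes to the electrophilic oxygen-bearing carbon C6 and zirconium to C7, and iodinolysis with retention leaves iodine trans to oxygen, the E geometry needed for the key step.

Step 10
Reactants: 7 (R)-5-methyl-2-(triisopropylsilyloxy)cyclohex-4-en-1-one; 16 1-({[(E)-2-iodo-4-(trityloxy)but-1-en-1-yl]oxy}methyl)-4-methoxybenzene
Product: 19 (3R,8R)-tertiary alcohol, (1R,6R)-1-{(E)-1-[(4-methoxybenzyl)oxy]-4-(trityloxy)but-1-en-2-yl}-3-methyl-6-(triisopropylsilyloxy)cyclohex-3-en-1-ol, via alkenyllithium 17 (not isolated), via alkenylcerium dichloride 18 (not isolated)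
Conditions: 16, t-BuLi (2.0 equiv), Et2O, −100 °C; CeCl3·2LiCl, THF, −78 °C; then 7, −78 °C
Reagents that add atoms: none
Why: Iodine–lithium exchange with retention is followed at once by transmetalation to cerium, which should suppress both anti elimination of the β-alkoxide and enolisation of the β,γ-unsaturated ketone. The organocerium 1,2-addition should occur trans to the bulky C3 silyloxy group and set C8 (R).

Step 11
Reactants: 19 (3R,8R)-tertiary alcohol
Product: 20 methyl ether of 19 (C8 methoxy, C3 triisopropylsilyloxy)
Conditions: KH, MeI, THF, 0 °C to rt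
Reagents that add atoms: iodomethane, C[I]
Why: Williamson methylation of the tertiary potassium alkoxide; the triisopropylsilyl ether should stay on O3 where a smaller silyl group could migrate.

Step 12
Reactants: 20 methyl ether of 19
Product: 21 (1R,2R)-2-methoxy-4-methyl-2-{(E)-1-[(4-methoxybenzyl)oxy]-4-(trityloxy)but-1-en-2-yl}cyclohex-4-en-1-ol
Conditions: Bu4NF, THF, rt
Reagents that add atoms: none
Why: Fluoride cleaves the Si–O bond; the trityl ether, the enol ether and the tertiary allylic methyl ether are stable to the basic medium.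

Step 13
Reactants: 21 (1R,2R)-secondary alcohol
Product: 22 (R)-2-methoxy-4-methyl-2-{(E)-1-[(4-methoxybenzyl)oxy]-4-(trityloxy)but-1-en-2-yl}cyclohex-4-en-1-one (C3 ketone)
Conditions: Dess–Martin periodinane, NaHCO3, CH2Cl2, 0 °C
Reagents that add atoms: none
Why: Buffered Dess–Martin oxidation spares the acid-labile enol ether; the C3 stereocentre has served to set C8 and is erased here.

Step 14
Reactants: 22 (R)-α-methoxy ketone; 23 vinylmagnesium bromide
Product: 24 (1R,2R)-1-ethenyl-2-methoxy-4-methyl-2-{(E)-1-[(4-methoxybenzyl)oxy]-4-(trityloxy)but-1-en-2-yl}cyclohex-4-en-1-ol (alkenyl groups trans)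
Conditions: THF/CH2Cl2, −78 °C
Reagents that add atoms: none
Why: Chelation-controlled Grignard addition: magnesium bridges the carbonyl oxygen and the α-methoxy oxygen, the alkenyl arm stands perpendicular to the chelate and vinyl enters anti to it, which should give the trans dialkenyl carbinol.

Step 15
Reactants: 24 (1R,2R)-trans-dialkenyl carbinol
Product: 26 (6S)-ten-membered bis(enol ether), 3-(trimethylsilyloxy)-8-methoxy-6-[(4-methoxybenzyl)oxy]-10-methyl-7-[2-(trityloxy)ethyl]cyclodeca-1(10),3,7-triene (1(10)Z,3Z,7Z), via potassium enolate 25 (not isolated)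
Conditions: KH, 18-crown-6, THF, 0 °C to rt; then Me3SiCl, Et3N, −78 °C
Reagents that add atoms: chlorotrimethylsilane, C[Si](C)(C)Cl
Why: KH with the crown ether gives the free C3 potassium alkoxide, which weakens the C3–C8 bond; a concerted [3,3] shift through the chair array C5=C4–C3–C8–C7=C6 then joins C5 to C6 and breaks C3–C8, and the resulting enolate 25 is silylated on oxygen. The closest known reaction type is the anionic oxy-Cope ring expansion of trans-1,2-divinylcyclohexanols to cyclodec-5-enones. No ring is closed end to end: the ten-membered ring arises because the bond shared by the two arms of the cyclohexene is cut, a four-carbon ring expansion. The one new stereocentre, C6, is controlled by chirality transfer from C3 and C8 together with the E geometry of the enol ether. The trans dialkenyl ring can reach only the chair in which both ring bonds are equatorial, the O6 substituent of the E terminus is then equatorial, and C5 bonds to one face of C6 only, which should give 6S. The step needs chair over boat, a concerted path, and an enolate that keeps its position. The first is secured by the trans arrangement. The second is helped by the methoxy and PMB-oxy donors, which disfavour heterolysis to an allyl anion. The third is secured by silylating cold before proton transfer to the doubly activated C2. The C1=C10 alkene is held Z by the six-membered ring and cannot take part, because the reacting arms are equatorial and point away from it.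

Step 16
Reactants: 26 (6S)-bis(enol ether)
Product: 27 (6S)-8-methoxy-6-[(4-methoxybenzyl)oxy]-10-methyl-7-[2-(trityloxy)ethyl]cyclodeca-1(10),4,7-trien-3-one (1(10)Z,4Z,7Z)
Conditions: Pd(OAc)2 (1.1 equiv), MeCN, rt
Reagents that add atoms: none
Why: Saegusa–Ito oxidation: divalent palladium exchanges with the trimethylsilyl enol ether and β-hydride elimination gives the C4=C5 enone, while the methyl enol ether cannot transmetalate; the ring-cis enone is the stable geometry in a ten-membered ring.

Step 17
Reactants: 27 (6S)-trienone
Product: 28 (6S,7S)-6-[(4-methoxybenzyl)oxy]-10-methyl-7-[2-(trityloxy)ethyl]cyclodeca-1(10),4-diene-3,8-dione (1(10)Z,4Z; H7 cis to H6)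
Conditions: pyridinium p-toluenesulfonate (cat.), acetone/H2O, 0 °C
Reagents that add atoms: water, O
Why: Mild acid hydrolysis of the strained ring-trans tetrasubstituted enol ether (protonation at C7, then loss of methanol) with an acid too weak to ionise the trityl or PMB ether. In the conformer that keeps H6 in the plane of C7=C8 to avoid allylic strain with the methoxy group, the outer face of the alkene is the one syn to O6, so the proton should arrive there and place H7 cis to H6.

Step 18
Reactants: 28 (6S,7S)-dienedione
Product: 29 (6R,7S)-4-iodo-6-[(4-methoxybenzyl)oxy]-10-methyl-7-[2-(trityloxy)ethyl]cyclodeca-1(10),4-diene-3,8-dione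
Conditions: I2, pyridine, CH2Cl2, 0 °C to rt
Reagents that add atoms: iodine, [I][I]
Why: α-Iodination of an enone by conjugate addition of pyridine, iodination of the enolate and elimination; the reversible pyridine addition also equilibrates any ring-trans enone to the cis isomer.

Step 19
Reactants: 29 α-iodoenone
Product: 30 (6S,7S)-4-(hydroxymethyl)-6-[(4-methoxybenzyl)oxy]-10-methyl-7-[2-(trityloxy)ethyl]cyclodeca-1(10),4-diene-3,8-dione
Conditions: Bu3SnCH2OH, Pd(PPh3)4 (cat.), 1,4-dioxane, 80 °C
Reagents that add atoms: (tributylstannyl)methanol, CCCC[Sn](CCCC)(CCCC)CO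
Why: Stille coupling of the α-iodoenone with a hydroxymethylstannane brings in C15 with retention of the alkene geometry under neutral conditions that do not enolise the ketones.

Step 20
Reactants: 30 hydroxymethyl enone
Product: 31 O15-TBS ether of 30
Conditions: t-BuMe2SiCl, imidazole, CH2Cl2, 0 °C
Reagents that add atoms: tert-butyldimethylsilyl chloride, CC(C)(C)[Si](C)(C)Cl
Why: Silylation of the only free hydroxyl; the primary allylic silyl ether is kept to the last step.

Step 21
Reactants: 31 O15-TBS enone
Product: 32 (3S,6S,7S)-3-hydroxy-4-[(tert-butyldimethylsilyloxy)methyl]-6-[(4-methoxybenzyl)oxy]-10-methyl-7-[2-(trityloxy)ethyl]cyclodeca-1(10),4-dien-8-one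
Conditions: (R)-2-methyl-CBS-oxazaborolidine, catecholborane, toluene/CH2Cl2, −78 °C
Reagents that add atoms: none
Why: Corey–Bakshi–Shibata reduction; the conjugated, more basic enone carbonyl binds the catalyst and should be reduced well before the hindered saturated C8 ketone at −78 °C. With the α-branched alkenyl side as the large group, the (R)-catalyst should give 3S.

Step 22
Reactants: 32 (3S)-allylic alcohol
Product: 33 O3-acetate of 32
Conditions: Ac2O, pyridine, DMAP (cat.), CH2Cl2, 0 °C
Reagents that add atoms: acetic anhydride, CC(=O)OC(C)=O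
Why: DMAP-catalysed acetylation of the secondary allylic alcohol; because C13 is later introduced without strong base, the acetate can stay to the end.

Step 23
Reactants: 33 O3-acetate
Product: 34 (3S,6S,7S)-3-acetoxy-4-[(tert-butyldimethylsilyloxy)methyl]-7-(2-hydroxyethyl)-6-[(4-methoxybenzyl)oxy]-10-methylcyclodeca-1(10),4-dien-8-one (in equilibrium with its cyclic hemiketal)
Conditions: HCO2H/Et2O (1:1), 0 °C, short contact
Reagents that add atoms: none
Why: Trityl ethers ionise in formic acid within minutes, while a primary silyl ether, the PMB ether and the acetate should survive a short exposure.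

Step 24
Reactants: 34 primary alcohol
Product: 35 C12 aldehyde, (3S,6S,7S)-3-acetoxy-4-[(tert-butyldimethylsilyloxy)methyl]-6-[(4-methoxybenzyl)oxy]-10-methyl-7-(2-oxoethyl)cyclodeca-1(10),4-dien-8-one
Conditions: Dess–Martin periodinane, NaHCO3, CH2Cl2, 0 °C
Reagents that add atoms: none
Why: Neutral oxidation of the open hydroxy ketone form to the aldehyde; no acid or base is present that could turn the 1,4-dicarbonyl unit into a furan or an aldol product.

Step 25
Reactants: 35 C12 aldehyde
Product: 36 C12 α-methylene aldehyde (C11=C13)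
Conditions: aq. CH2O, pyrrolidine (cat.), EtCO2H (cat.), i-PrOH, 45 °C
Reagents that add atoms: formaldehyde, C=O
Why: Amine-catalysed Mannich condensation and elimination (α-methylenation of an aldehyde) under almost neutral conditions introduces C13 without a strong base, so the acetate, the C8 ketone and C7 are not disturbed.

Step 26
Reactants: 36 α-methylene aldehyde
Product: 37 α-substituted acrylic acid (C12 acid)
Conditions: NaClO2, NaH2PO4, 2-methylbut-2-ene, t-BuOH/H2O, 0 °C
Reagents that add atoms: sodium chlorite, [Na+].[O-]Cl=O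
Why: Pinnick oxidation takes an enal to the acid without touching alkenes; the scavenger removes hypochlorous acid before it can attack C1=C10 or the PMB ring.

Step 27
Reactants: 37 acrylic acid
Product: 39 (3S,6S,7S)-3-acetoxy-15-(tert-butyldimethylsilyloxy)-8-oxogermacra-1(10)Z,4Z,11(13)-trien-12,6-olide (cis-fused), via hydroxy acid 38 (not isolated)
Conditions: DDQ, CH2Cl2/pH 7 buffer, 0 °C to rt; then PPTS (cat.), CH2Cl2, rt if needed
Reagents that add atoms: none
Why: Oxidative removal of the PMB ether frees O6, which lies cis to the acrylic acid on C7 and closes the γ-lactone. O6 is unmasked only now, when C3 is an ester and C8 still a ketone, so neither a furan nor the 8,12-lactone can form.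

Step 28
Reactants: 39 8-oxo lactone
Product: 40 (3S,6S,7R,8R)-3-acetoxy-15-(tert-butyldimethylsilyloxy)-8-hydroxygermacra-1(10)Z,4Z,11(13)-trien-12,6-olide
Conditions: (S)-2-methyl-CBS-oxazaborolidine, BH3·SMe2, THF, −30 °C
Reagents that add atoms: none
Why: CBS reduction with the branched C7 side as the large group should give 8R; the same face is the one opposite the C7–C11 bond of the cis-fused lactone, so reagent and substrate agree. Catalysed borane does not reduce the α-methylene lactone, which borohydride could attack in the conjugate sense.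

Step 29
Reactants: 40 8-hydroxy lactone
Product: 41 (1R,3S,6S,7R,8R,10S)-3-acetoxy-15-(tert-butyldimethylsilyloxy)-1,10-epoxy-8-hydroxygermacra-4Z,11(13)-dien-12,6-olide
Conditions: VO(acac)2 (cat.), t-BuOOH, CH2Cl2, 0 °C to rt
Reagents that add atoms: tert-butyl hydroperoxide, CC(C)(C)OO
Why: Hydroxyl-directed epoxidation of a homoallylic alcohol: the vanadium alkoxide of O8 should deliver oxygen to the near face of the electron-rich C1=C10, syn to O8. The C4=C5 alkene (three allylic oxygens) and C11=C13 are too electron-poor to react.

Step 30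
Reactants: 41 epoxy alcohol
Product: 42 O15-TBS ether of 43
Conditions: methacrylic anhydride, Et3N, DMAP, CH2Cl2, 0 °C to rt
Reagents that add atoms: methacrylic anhydride, C=C(C)C(=O)OC(=O)C(C)=C
Why: DMAP-catalysed acylation of the hindered secondary alcohol; once O8 is acylated the lactone can no longer move to it.

Step 31
Reactants: 42 O15-TBS ether
Product: 43 (1R,3S,6S,7R,8R,10S)-3-acetoxy-1,10-epoxy-15-hydroxy-8-(methacryloyloxy)germacra-4Z,11(13)-dien-12,6-olide
Conditions: HF·pyridine, pyridine, THF, 0 °C
Reagents that add atoms: none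
Why: Buffered hydrogen fluoride cleaves the primary silyl ether without base, so the acetate should not shift from O3 to O15 and the Michael acceptors and epoxide stay intact.

## Compound list

1 | D-allylglycine, (R)-2-aminopent-4-enoic acid | C=CC[C@@H](N)C(=O)O | starting material
2 | (R)-2-hydroxypent-4-enoic acid | C=CC[C@@H](O)C(=O)O | intermediate
3 | (R)-2-hydroxy-N-methoxy-N-methylpent-4-enamide | C=CC[C@@H](O)C(=O)N(C)OC | intermediate
4 | (R)-N-methoxy-N-methyl-2-(triisopropylsilyloxy)pent-4-enamide | C=CC[C@@H](O[Si](C(C)C)(C(C)C)C(C)C)C(=O)N(C)OC | intermediate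
5 | 2-methylallylmagnesium chloride | C=C(C)C[Mg]Cl | starting material
6 | (R)-2-methyl-5-(triisopropylsilyloxy)octa-1,7-dien-4-one | C=CC[C@@H](O[Si](C(C)C)(C(C)C)C(C)C)C(=O)CC(C)=C | intermediate
7 | (R)-5-methyl-2-(triisopropylsilyloxy)cyclohex-4-en-1-one | CC1=CC[C@@H](O[Si](C(C)C)(C(C)C)C(C)C)C(=O)C1 | intermediate
8 | 4-methoxybenzyl alcohol | COc1ccc(CO)cc1 | starting material
9 | trichloroethene | ClC=C(Cl)Cl | starting material
10 | 1-{[(E)-1,2-dichloroethenyl]oxymethyl}-4-methoxybenzene | COc1ccc(CO/C(Cl)=C\Cl)cc1 | intermediate
11 | oxirane | C1CO1 | starting material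
12 | lithium [(4-methoxybenzyl)oxy]ethynide | [Li]C#COCc1ccc(OC)cc1 | intermediate
13 | 4-[(4-methoxybenzyl)oxy]but-3-yn-1-ol | COc1ccc(COC#CCCO)cc1 | intermediate
14 | 1-methoxy-4-({[4-(trityloxy)but-1-yn-1-yl]oxy}methyl)benzene | COc1ccc(COC#CCCOC(c2ccccc2)(c2ccccc2)c2ccccc2)cc1 | intermediate
15 | chloridobis(cyclopentadienyl){(E)-1-[(4-methoxybenzyl)oxy]-4-(trityloxy)but-1-en-2-yl}zirconium | COc1ccc(CO/C=C(/[Zr](Cl)(C2C=CC=C2)C2C=CC=C2)CCOC(c2ccccc2)(c2ccccc2)c2ccccc2)cc1 | intermediate
16 | 1-({[(E)-2-iodo-4-(trityloxy)but-1-en-1-yl]oxy}methyl)-4-methoxybenzene | COc1ccc(CO/C=C(/I)CCOC(c2ccccc2)(c2ccccc2)c2ccccc2)cc1 | intermediate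
17 | {(Z)-1-[(4-methoxybenzyl)oxy]-4-(trityloxy)but-1-en-2-yl}lithium | COc1ccc(CO/C=C(/[Li])CCOC(c2ccccc2)(c2ccccc2)c2ccccc2)cc1 | intermediate
18 | dichlorido{(E)-1-[(4-methoxybenzyl)oxy]-4-(trityloxy)but-1-en-2-yl}cerium | COc1ccc(CO/C=C(/[Ce](Cl)Cl)CCOC(c2ccccc2)(c2ccccc2)c2ccccc2)cc1 | intermediate
19 | (1R,6R)-1-{(E)-1-[(4-methoxybenzyl)oxy]-4-(trityloxy)but-1-en-2-yl}-3-methyl-6-(triisopropylsilyloxy)cyclohex-3-en-1-ol | CC(C)[Si](C(C)C)(C(C)C)O[C@@H]1CC=C(C)C[C@@]1(O)/C(CCOC(c2ccccc2)(c2ccccc2)c2ccccc2)=C/OCc1ccc(OC)cc1 | intermediate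
20 | methyl ether of 19 (C8 methoxy, C3 triisopropylsilyloxy; 3R,8R) | CC(C)[Si](C(C)C)(C(C)C)O[C@@H]1CC=C(C)C[C@@]1(OC)/C(CCOC(c2ccccc2)(c2ccccc2)c2ccccc2)=C/OCc1ccc(OC)cc1 | intermediate
21 | (1R,2R)-2-methoxy-4-methyl-2-{(E)-1-[(4-methoxybenzyl)oxy]-4-(trityloxy)but-1-en-2-yl}cyclohex-4-en-1-ol | O[C@@H]1CC=C(C)C[C@@]1(OC)/C(CCOC(c2ccccc2)(c2ccccc2)c2ccccc2)=C/OCc1ccc(OC)cc1 | intermediate
22 | (R)-2-methoxy-4-methyl-2-{(E)-1-[(4-methoxybenzyl)oxy]-4-(trityloxy)but-1-en-2-yl}cyclohex-4-en-1-one | O=C1CC=C(C)C[C@@]1(OC)/C(CCOC(c2ccccc2)(c2ccccc2)c2ccccc2)=C/OCc1ccc(OC)cc1 | intermediate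
23 | vinylmagnesium bromide | C=C[Mg]Br | starting material
24 | (1R,2R)-1-ethenyl-2-methoxy-4-methyl-2-{(E)-1-[(4-methoxybenzyl)oxy]-4-(trityloxy)but-1-en-2-yl}cyclohex-4-en-1-ol | C=C[C@]1(O)CC=C(C)C[C@@]1(OC)/C(CCOC(c2ccccc2)(c2ccccc2)c2ccccc2)=C/OCc1ccc(OC)cc1 | intermediate
25 | potassium enolate of the ring-expanded C3 ketone (6S) | COc1ccc(CO[C@H]2C/C=C(\[O-])C/C=C(C)\C/C(OC)=C2\CCOC(c3ccccc3)(c3ccccc3)c3ccccc3)cc1.[K+] | intermediate
26 | (6S)-3-(trimethylsilyloxy)-8-methoxy-6-[(4-methoxybenzyl)oxy]-10-methyl-7-[2-(trityloxy)ethyl]cyclodeca-1(10),3,7-triene (1(10)Z,3Z,7Z) | COc1ccc(CO[C@H]2C/C=C(\O[Si](C)(C)C)C/C=C(C)\C/C(OC)=C2\CCOC(c3ccccc3)(c3ccccc3)c3ccccc3)cc1 | intermediate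
27 | (6S)-8-methoxy-6-[(4-methoxybenzyl)oxy]-10-methyl-7-[2-(trityloxy)ethyl]cyclodeca-1(10),4,7-trien-3-one (1(10)Z,4Z,7Z) | COc1ccc(CO[C@H]2/C=C\C(=O)C/C=C(C)\C/C(OC)=C2\CCOC(c3ccccc3)(c3ccccc3)c3ccccc3)cc1 | intermediate
28 | (6S,7S)-6-[(4-methoxybenzyl)oxy]-10-methyl-7-[2-(trityloxy)ethyl]cyclodeca-1(10),4-diene-3,8-dione (1(10)Z,4Z) | COc1ccc(CO[C@H]2/C=C\C(=O)C/C=C(C)\CC(=O)[C@H]2CCOC(c3ccccc3)(c3ccccc3)c3ccccc3)cc1 | intermediate
29 | 4-iodo derivative of 28 | COc1ccc(CO[C@H]2/C=C(/I)C(=O)C/C=C(C)\CC(=O)[C@H]2CCOC(c3ccccc3)(c3ccccc3)c3ccccc3)cc1 | intermediate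
30 | 4-(hydroxymethyl) derivative of 28 | COc1ccc(CO[C@H]2/C=C(/CO)C(=O)C/C=C(C)\CC(=O)[C@H]2CCOC(c3ccccc3)(c3ccccc3)c3ccccc3)cc1 | intermediate
31 | O15-TBS ether of 30 | COc1ccc(CO[C@H]2/C=C(/CO[Si](C)(C)C(C)(C)C)C(=O)C/C=C(C)\CC(=O)[C@H]2CCOC(c3ccccc3)(c3ccccc3)c3ccccc3)cc1 | intermediate
32 | (3S,6S,7S)-3-hydroxy-8-ketone | COc1ccc(CO[C@H]2/C=C(/CO[Si](C)(C)C(C)(C)C)[C@@H](O)C/C=C(C)\CC(=O)[C@H]2CCOC(c3ccccc3)(c3ccccc3)c3ccccc3)cc1 | intermediate
33 | O3-acetate of 32 | COc1ccc(CO[C@H]2/C=C(/CO[Si](C)(C)C(C)(C)C)[C@@H](OC(C)=O)C/C=C(C)\CC(=O)[C@H]2CCOC(c3ccccc3)(c3ccccc3)c3ccccc3)cc1 | intermediate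
34 | C12 primary alcohol (trityl removed) | COc1ccc(CO[C@H]2/C=C(/CO[Si](C)(C)C(C)(C)C)[C@@H](OC(C)=O)C/C=C(C)\CC(=O)[C@H]2CCO)cc1 | intermediate
35 | C12 aldehyde | COc1ccc(CO[C@H]2/C=C(/CO[Si](C)(C)C(C)(C)C)[C@@H](OC(C)=O)C/C=C(C)\CC(=O)[C@H]2CC=O)cc1 | intermediate
36 | C12 α-methylene aldehyde | COc1ccc(CO[C@H]2/C=C(/CO[Si](C)(C)C(C)(C)C)[C@@H](OC(C)=O)C/C=C(C)\CC(=O)[C@H]2C(=C)C=O)cc1 | intermediate
37 | C12 acrylic acid | COc1ccc(CO[C@H]2/C=C(/CO[Si](C)(C)C(C)(C)C)[C@@H](OC(C)=O)C/C=C(C)\CC(=O)[C@H]2C(=C)C(=O)O)cc1 | intermediate
38 | 6-hydroxy acrylic acid | O[C@H]1/C=C(/CO[Si](C)(C)C(C)(C)C)[C@@H](OC(C)=O)C/C=C(C)\CC(=O)[C@H]1C(=C)C(=O)O | intermediate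
39 | (3S,6S,7S)-3-acetoxy-15-(tert-butyldimethylsilyloxy)-8-oxogermacra-1(10)Z,4Z,11(13)-trien-12,6-olide | O=C1C/C(C)=C\C[C@H](OC(C)=O)/C(CO[Si](C)(C)C(C)(C)C)=C\[C@@H]2OC(=O)C(=C)[C@@H]21 | intermediate
40 | (3S,6S,7R,8R)-3-acetoxy-15-(tert-butyldimethylsilyloxy)-8-hydroxygermacra-1(10)Z,4Z,11(13)-trien-12,6-olide | O[C@@H]1C/C(C)=C\C[C@H](OC(C)=O)/C(CO[Si](C)(C)C(C)(C)C)=C\[C@@H]2OC(=O)C(=C)[C@@H]21 | intermediate
41 | (1R,3S,6S,7R,8R,10S)-3-acetoxy-15-(tert-butyldimethylsilyloxy)-1,10-epoxy-8-hydroxygermacra-4Z,11(13)-dien-12,6-olide | O[C@@H]1C[C@]2(C)O[C@@H]2C[C@H](OC(C)=O)/C(CO[Si](C)(C)C(C)(C)C)=C\[C@@H]2OC(=O)C(=C)[C@@H]21 | intermediate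
42 | O15-TBS ether of 43 | C=C(C)C(=O)O[C@@H]1C[C@]2(C)O[C@@H]2C[C@H](OC(C)=O)/C(CO[Si](C)(C)C(C)(C)C)=C\[C@@H]2OC(=O)C(=C)[C@@H]21 | intermediate
43 | (1R,3S,6S,7R,8R,10S)-3-acetoxy-1,10-epoxy-15-hydroxy-8-(methacryloyloxy)germacra-4Z,11(13)-dien-12,6-olide (CNP0319155.2) | C=C(C)C(=O)O[C@@H]1C[C@]2(C)O[C@@H]2C[C@H](OC(C)=O)/C(CO)=C\[C@@H]2OC(=O)C(=C)[C@@H]21 | target

## Step count and least certain steps

Total step count: 31. Longest linear sequence: 27 steps (steps 1–5 and 10–31, from 1). The alkenyl iodide branch (steps 6–9) has 4 steps.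

Step 15 (key step). Two processes could spoil it. Proton transfer before silylation could move the enolate from C3/C4 to the doubly activated C2, which would lose the regiochemistry that step 16 needs. A stepwise cleavage of C3–C8 followed by recombination could erode chirality transfer to C6. The fallback sets out from 24 and returns at 26. The tertiary hydroxyl is silylated (Me3SiCl, imidazole) to the trimethylsilyl ether F6, which is then rearranged thermally without base (toluene, 180–200 °C, sealed base-washed vessel). This neutral siloxy-Cope shift gives the silyl enol ether 26 directly, with no free enolate or alkoxide at any time.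

Step 10. Anti elimination of the β-alkoxide from alkenyllithium 17 (the C–Li bond is anti-periplanar to C6–O) could outrun transmetalation, and the organometallic could enolise ketone 7. The fallback avoids a carbanion; it sets out from 2 and returns at 20. The hydroxyl of 2 is silylated (TIPSOTf, 2,6-lutidine; aqueous K2CO3 work-up) to (R)-2-(triisopropylsilyloxy)pent-4-enoic acid F1. This is converted with oxalyl chloride into the acid chloride F2. F2 is coupled with alkenylzirconocene 15 (CuI catalysis) to the β-alkoxy enone F3. Reagent 5 is then added under Felkin–Anh control by the non-chelating silyloxy group to give the tertiary alcohol F4. Methylation (KH, MeI) gives the methyl ether F5, and ring-closing metathesis of F5 closes the cyclohexene to 20.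

Step 17. Facial selectivity of protonation at C7 may be poor on the mobile ring, the trityl ether may be partly lost, and C1=C10 may drift into conjugation with the new ketone. The fallback sets out from 27 and returns at 33. The hydrolysis product is carried as a C7 mixture through steps 18–22. The 7-epimer of the acetate, F7, is then separated and equilibrated at the ketone α-carbon with DBU in toluene (thermodynamic instead of kinetic control, with recycling). This feeds 33.

Step 21. The C8 ketone may be reduced as well, or the ring conformation may override the catalyst at C3. The fallback sets out from 31 and returns at 33. A Luche reduction (NaBH4, CeCl3, MeOH, −78 °C) takes the lanthanide-activated enone first. If the 3-epimeric alcohol F8 predominates, a Mitsunobu reaction with acetic acid (PPh3, DIAD) inverts C3 and gives acetate 33 directly.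

Step 29. The Lewis-acidic catalyst may trigger transannular opening of the new epoxide, the lactone may shift to the free O8, or oxygen may arrive on the wrong face if the hydroxyl cannot reach the alkene. The fallback sets out from 40 and returns at 42. O8 is acylated first (methacrylic anhydride, Et3N, DMAP) to the methacrylate F9. F9 is then epoxidised with dimethyldioxirane in acetone at −20 °C, a neutral reagent that attacks the electron-rich C1=C10 from the outer face.

## Further compounds

F1 | step 10 | (R)-2-(triisopropylsilyloxy)pent-4-enoic acid | C=CC[C@@H](O[Si](C(C)C)(C(C)C)C(C)C)C(=O)O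
F2 | step 10 | (R)-2-(triisopropylsilyloxy)pent-4-enoyl chloride | C=CC[C@@H](O[Si](C(C)C)(C(C)C)C(C)C)C(Cl)=O
F3 | step 10 | (R,E)-1-[(4-methoxybenzyl)oxy]-2-[2-(trityloxy)ethyl]-4-(triisopropylsilyloxy)hepta-1,6-dien-3-one | C=CC[C@@H](O[Si](C(C)C)(C(C)C)C(C)C)C(=O)/C(CCOC(c1ccccc1)(c1ccccc1)c1ccccc1)=C/OCc1ccc(OC)cc1
F4 | step 10 | tertiary alcohol from addition of 5 to F3 (open-chain, C8 as in 19) | C=CC[C@@H](O[Si](C(C)C)(C(C)C)C(C)C)[C@@](O)(CC(C)=C)/C(CCOC(c1ccccc1)(c1ccccc1)c1ccccc1)=C/OCc1ccc(OC)cc1
F5 | step 10 | methyl ether of F4 | C=CC[C@@H](O[Si](C(C)C)(C(C)C)C(C)C)[C@@](OC)(CC(C)=C)/C(CCOC(c1ccccc1)(c1ccccc1)c1ccccc1)=C/OCc1ccc(OC)cc1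
F6 | step 15 | O3-trimethylsilyl ether of 24 | C=C[C@]1(O[Si](C)(C)C)CC=C(C)C[C@@]1(OC)/C(CCOC(c2ccccc2)(c2ccccc2)c2ccccc2)=C/OCc1ccc(OC)cc1
F7 | step 17 | 7-epimer of 33 | COc1ccc(CO[C@H]2/C=C(/CO[Si](C)(C)C(C)(C)C)[C@@H](OC(C)=O)C/C=C(C)\CC(=O)[C@@H]2CCOC(c3ccccc3)(c3ccccc3)c3ccccc3)cc1
F8 | step 21 | 3-epimer of 32 | COc1ccc(CO[C@H]2/C=C(/CO[Si](C)(C)C(C)(C)C)[C@H](O)C/C=C(C)\CC(=O)[C@H]2CCOC(c3ccccc3)(c3ccccc3)c3ccccc3)cc1
F9 | step 29 | 8-O-methacrylate of 40 | C=C(C)C(=O)O[C@@H]1C/C(C)=C\C[C@H](OC(C)=O)/C(CO[Si](C)(C)C(C)(C)C)=C\[C@@H]2OC(=O)C(=C)[C@@H]21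
A1 | alternative 1 | open-chain C1 aldehyde with C3 methyl enone | CC(=O)/C(CO[Si](c1ccccc1)(c1ccccc1)C(C)(C)C)=C\[C@H](O[Si](CC)(CC)CC)[C@@H]([C@@H](C[C@](C)(OCOC)C=O)O[Si](C)(C)C(C)(C)C)C(=C)CO[Si](CC)(CC)CC
A2 | alternative 1 | ten-membered β-hydroxy enone | CC(C)(C)[Si](C)(C)O[C@@H]1C[C@](C)(OCOC)[C@@H](O)CC(=O)/C(CO[Si](c2ccccc2)(c2ccccc2)C(C)(C)C)=C\[C@H](O[Si](CC)(CC)CC)[C@@H]1C(=C)CO[Si](CC)(CC)CC
A3 | alternative 2 | 3-(bromomethyl)butenolide with tethered C8 aldehyde | O=CC/C(C)=C\C[C@H](OC(C)=O)/C(CO[Si](C)(C)C(C)(C)C)=C\[C@@H]1OC(=O)C(CBr)=C1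
A4 | alternative 2 | ten-membered C8 alcohol with cis-fused α-methylene lactone (same compound as 40) | O[C@@H]1C/C(C)=C\C[C@H](OC(C)=O)/C(CO[Si](C)(C)C(C)(C)C)=C\[C@@H]2OC(=O)C(=C)[C@@H]21
A5 | alternative 3 | hydroazulenol mesylate (C6 hydroxyl, C1 mesylate anti to the C6–C10 bond) | CC(C)(C)[Si](C)(C)O[C@@H]1C[C@]2(C)[C@H](OS(C)(=O)=O)C[C@H](OCc3ccc(OC)cc3)C(CO[Si](c3ccccc3)(c3ccccc3)C(C)(C)C)=C[C@]2(O)[C@@H]1CC(=O)OC(C)(C)C
A6 | alternative 3 | Z,Z-cyclodecadienone | CC(C)(C)[Si](C)(C)O[C@@H]1C/C(C)=C\C[C@H](OCc2ccc(OC)cc2)/C(CO[Si](c2ccccc2)(c2ccccc2)C(C)(C)C)=C\C(=O)[C@@H]1CC(=O)OC(C)(C)C
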